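The tertiary C1 hydroxyl and the secondary C4 hydroxyl lie cis on either side of the C5=C6 double bond of the cyclohexene ring, the pattern left when a peroxide bridge between C1 and C4 is reduced. A single photooxygenation of the C1=C6–C5=C4 cyclohexadiene therefore forms both C–O bonds, sets the quaternary C1 and the C4 stereocentres and moves the alkene to C5=C6, the free C2 hydroxyl steering oxygen to its own face. The diene, already carrying the C3 benzoate (trans to the C2 hydroxyl) and the C7 benzoate, is built from D-arabinose by a double Wittig ring closure on an acetonide-protected keto-aldehyde.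

Key step: step 10

Remark: atoms are numbered as in the target name (C7 = benzoyloxymethyl carbon). Arabinose C1–C5 become C4, C3, C2, C1 and C7; the two carbons of the bis-phosphonium salt become C5 and C6. O2/O3 of the sugar are carried through the olefination as a trans-acetonide, because a benzoate β to the ketone would be prone to base-induced elimination under the ylide; the C3 benzoate is therefore introduced after ring closure.

Step 1
Reactants: 1 D-arabinose
Product: 2 D-arabinose diethyl dithioacetal
Conditions: EtSH, conc. HCl, 0 °C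
Reagents that add atoms: ethanethiol, CCS
Why: Acid-catalysed dithioacetalisation traps the open-chain aldehyde, masking C1 and leaving an acyclic tetraol whose stereocentres are untouched.

Step 2
Reactants: 2 D-arabinose diethyl dithioacetal
Product: 3 2,3:4,5-di-O-isopropylidene-D-arabinose diethyl dithioacetal
Conditions: Me2C(OMe)2, acetone, TsOH (cat.), rt
Reagents that add atoms: 2,2-dimethoxypropane, COC(C)(C)OC
Why: Acid-catalysed transketalisation should give the favoured pair of dioxolanes, the trans-disubstituted ring on the threo 2,3-diol and the terminal ring on O4/O5.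

Step 3
Reactants: 3 2,3:4,5-di-O-isopropylidene-D-arabinose diethyl dithioacetal
Product: 4 2,3-O-isopropylidene-D-arabinose diethyl dithioacetal (4-OH and 5-OH free)
Conditions: AcOH/H2O (7:3), 40 °C, stopped at the mono-acetonide
Reagents that add atoms: none
Why: Selective acetal hydrolysis, since the monosubstituted terminal dioxolane is cleaved faster in dilute acid than the internal trans-4,5-disubstituted one; over-hydrolysed material can be returned to step 2.

Step 4
Reactants: 4 2,3-O-isopropylidene-D-arabinose diethyl dithioacetal; 5 benzoyl chloride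
Product: 6 5-O-benzoyl-2,3-O-isopropylidene-D-arabinose diethyl dithioacetal
Conditions: BzCl (1.05 equiv), pyridine, CH2Cl2, −30 °C
Reagents that add atoms: benzoyl chloride, O=C(Cl)c1ccccc1
Why: Regioselective acylation of the primary 5-hydroxyl over the secondary 4-hydroxyl at low temperature installs the future C7 benzoate.

Step 5
Reactants: 6 5-O-benzoyl-2,3-O-isopropylidene-D-arabinose diethyl dithioacetal
Product: 7 5-O-benzoyl-2,3-O-isopropylidene-D-threo-pentos-4-ulose diethyl dithioacetal
Conditions: (COCl)2, DMSO, CH2Cl2, −78 °C; Et3N, −78 → 0 °C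
Reagents that add atoms: none
Why: Swern oxidation converts the only free (secondary) alcohol into the ketone while tolerating thioacetal, acetonide and benzoate, and the adjacent centre keeps the more stable trans-dioxolane arrangement.

Step 6
Reactants: 7 5-O-benzoyl-2,3-O-isopropylidene-D-threo-pentos-4-ulose diethyl dithioacetal
Product: 8 5-O-benzoyl-2,3-O-isopropylidene-aldehydo-D-threo-pentos-4-ulose (C1 aldehyde, C4 ketone)
Conditions: I2, NaHCO3, acetone/H2O, 0 °C; crude product dried and used at once
Reagents that add atoms: water, O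
Why: Iodine-mediated oxidative hydrolysis of the dithioacetal at bicarbonate pH should release the aldehyde without disturbing the acetonide, ketone or ester.

Step 7
Reactants: 8 5-O-benzoyl-2,3-O-isopropylidene-aldehydo-D-threo-pentos-4-ulose; 9 ethane-1,2-diylbis(triphenylphosphonium) dibromide
Product: 11 [(3aR,7aR)-2,2-dimethyl-3a,7a-dihydro-1,3-benzodioxol-4-yl]methyl benzoate, via Z-alkenyl allylic ylide 10 (not isolated)
Conditions: 9, KN(SiMe3)2 (2 equiv), THF, −78 → 0 °C; then 8 added slowly at high dilution, −78 °C → rt
Reagents that add atoms: ethane-1,2-diylbis(triphenylphosphonium) dibromide, [Br-].[Br-].c1ccc(cc1)[P+](CC[P+](c1ccccc1)(c1ccccc1)c1ccccc1)(c1ccccc1)c1ccccc1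
Why: Double Wittig cyclo-olefination, in which the preformed bis-ylide should olefinate the more electrophilic aldehyde first with the Z-selectivity of a non-stabilised ylide under lithium-free conditions and the allylic ylide left on the chain then closes the six-membered ring on the ketone; the base-stable trans-dioxolane carries no leaving group prone to β-elimination and protects both stereocentres.

Step 8
Reactants: 11 [(3aR,7aR)-2,2-dimethyl-3a,7a-dihydro-1,3-benzodioxol-4-yl]methyl benzoate
Product: 12 [(5R,6R)-5,6-dihydroxycyclohexa-1,3-dien-1-yl]methyl benzoate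
Conditions: AcOH/H2O/THF (3:1:1), rt
Reagents that add atoms: none
Why: Acid-catalysed acetal hydrolysis is fast for the strained trans-fused dioxolane, so weak aqueous acid at room temperature should suffice and the acid-sensitive dienediol should not aromatise.

Step 9
Reactants: 12 [(5R,6R)-5,6-dihydroxycyclohexa-1,3-dien-1-yl]methyl benzoate; 5 benzoyl chloride
Product: 13 [(5R,6R)-5-(benzoyloxy)-6-hydroxycyclohexa-1,3-dien-1-yl]methyl benzoate (target numbering: C3 benzoate, free C2 hydroxyl, trans)
Conditions: BzCl (1.0 equiv), pyridine, CH2Cl2, −40 °C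
Reagents that add atoms: benzoyl chloride, O=C(Cl)c1ccccc1
Why: Regioselective acylation, since the C3 hydroxyl is flanked only by an unsubstituted diene carbon whereas the C2 hydroxyl is crowded by the C1 benzoyloxymethyl arm, so one equivalent of acid chloride at low temperature should benzoylate C3 preferentially.

Step 10
Reactants: 13 [(5R,6R)-5-(benzoyloxy)-6-hydroxycyclohexa-1,3-dien-1-yl]methyl benzoate; 14 dioxygen
Product: 15 [(1S,4S,7S,8S)-8-(benzoyloxy)-7-hydroxy-2,3-dioxabicyclo[2.2.2]oct-5-en-1-yl]methyl benzoate (peroxide bridge cis to the free hydroxyl)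
Conditions: O2, tetraphenylporphyrin (cat.), visible light, CH2Cl2, −30 °C; crude product carried on directly
Reagents that add atoms: dioxygen (as singlet oxygen), O=O
Why: Sensitised singlet oxygen acts as a two-atom dienophile and adds to the s-cis-locked C1=C6–C5=C4 diene in a concerted suprafacial [4+2] cycloaddition (hetero-Diels–Alder photooxygenation, the ascaridole-type reaction of cyclohexa-1,3-dienes), forming C1–O and C4–O together. The ring closed is the six-membered 3,6-dihydro-1,2-dioxine spanning C1 and C4, formed by that cycloaddition and giving the 2,3-dioxabicyclo[2.2.2]oct-5-ene. Because both C–O bonds form on one face, the C1 and C4 oxygens are necessarily cis, and the choice of face fixes both new stereocentres at once. That choice is substrate-controlled: in a non-hydrogen-bonding solvent the free allylic C2 hydroxyl should hydrogen-bond to the incoming oxygen and draw it to its own face, while the trans C3 benzoate shields the opposite face, so the two effects are matched. The step needs this facial selectivity and [4+2] over ene reaction at the allylic C–H bonds; the rigid cisoid diene secures the latter, and low temperature with prompt reduction guards the peroxide against rearrangement.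

Step 11
Reactants: 15 [(1S,4S,7S,8S)-8-(benzoyloxy)-7-hydroxy-2,3-dioxabicyclo[2.2.2]oct-5-en-1-yl]methyl benzoate
Product: 16 1α-benzoyloxymethyl-3α-benzoyloxycyclohex-5-en-1β,2β,4β-triol (1S,2S,3R,4S)
Conditions: thiourea, MeOH, 0 °C → rt
Reagents that add atoms: none
Why: Reductive cleavage of the peroxide O–O bond by thiourea (sulfur attacks oxygen) runs under neutral conditions with retention at C1 and C4, leaving both benzoates and the C5=C6 alkene intact.

Compound list
1 | D-arabinose | O=C[C@@H](O)[C@H](O)[C@H](O)CO | starting material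
2 | D-arabinose diethyl dithioacetal | CCSC(SCC)[C@@H](O)[C@H](O)[C@H](O)CO | intermediate
3 | 2,3:4,5-di-O-isopropylidene-D-arabinose diethyl dithioacetal | CCSC(SCC)[C@@H](OC(C)(C)O1)[C@H]1[C@H]2COC(C)(C)O2 | intermediate
4 | 2,3-O-isopropylidene-D-arabinose diethyl dithioacetal | CCSC(SCC)[C@@H](OC(C)(C)O1)[C@H]1[C@H](O)CO | intermediate
5 | benzoyl chloride | O=C(Cl)c1ccccc1 | starting material
6 | 5-O-benzoyl-2,3-O-isopropylidene-D-arabinose diethyl dithioacetal | CCSC(SCC)[C@@H](OC(C)(C)O1)[C@H]1[C@H](O)COC(=O)c1ccccc1 | intermediate
7 | 5-O-benzoyl-2,3-O-isopropylidene-D-threo-pentos-4-ulose diethyl dithioacetal | CCSC(SCC)[C@@H](OC(C)(C)O1)[C@H]1C(=O)COC(=O)c1ccccc1 | intermediate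
8 | 5-O-benzoyl-2,3-O-isopropylidene-aldehydo-D-threo-pentos-4-ulose | O=C[C@@H](OC(C)(C)O1)[C@H]1C(=O)COC(=O)c1ccccc1 | intermediate
9 | ethane-1,2-diylbis(triphenylphosphonium) dibromide | [Br-].[Br-].c1ccc(cc1)[P+](CC[P+](c1ccccc1)(c1ccccc1)c1ccccc1)(c1ccccc1)c1ccccc1 | starting material
10 | 2-{trans-2,2-dimethyl-5-[(1Z)-3-(triphenyl-λ5-phosphanylidene)prop-1-en-1-yl]-1,3-dioxolan-4-yl}-2-oxoethyl benzoate (Z-alkenyl allylic ylide; configuration from arabinose C2 and C3) | O=C(COC(=O)c1ccccc1)[C@H]1OC(C)(C)O[C@@H]1/C=C\C=P(c1ccccc1)(c1ccccc1)c1ccccc1 | intermediate (not isolated)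
11 | [(3aR,7aR)-2,2-dimethyl-3a,7a-dihydro-1,3-benzodioxol-4-yl]methyl benzoate (trans-fused) | O=C(OCC1=CC=C[C@@H](OC(C)(C)O2)[C@@H]12)c1ccccc1 | intermediate
12 | [(5R,6R)-5,6-dihydroxycyclohexa-1,3-dien-1-yl]methyl benzoate | O=C(OCC1=CC=C[C@@H](O)[C@@H]1O)c1ccccc1 | intermediate
13 | [(5R,6R)-5-(benzoyloxy)-6-hydroxycyclohexa-1,3-dien-1-yl]methyl benzoate | O=C(OCC1=CC=C[C@@H](OC(=O)c2ccccc2)[C@@H]1O)c1ccccc1 | intermediate
14 | dioxygen | O=O | starting material
15 | [(1S,4S,7S,8S)-8-(benzoyloxy)-7-hydroxy-2,3-dioxabicyclo[2.2.2]oct-5-en-1-yl]methyl benzoate | O=C(OC[C@@]12C=C[C@H](OO2)[C@@H](OC(=O)c3ccccc3)[C@@H]1O)c1ccccc1 | intermediate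
16 | 1α-benzoyloxymethyl-3α-benzoyloxycyclohex-5-en-1β,2β,4β-triol | O=C(OC[C@@]1(O)C=C[C@H](O)[C@@H](OC(=O)c2ccccc2)[C@@H]1O)c1ccccc1 | target

Total steps: 11. Longest linear sequence: 11 steps (from D-arabinose 1).

Steps most likely to fail

1. Step 10. Oxygen may add to the face away from the C2 hydroxyl if hydrogen-bond steering is too weak. Ene reaction at the allylic C–H bonds or rearrangement of the peroxide before reduction are further possibilities. The fallback sets out from 13 and returns at 16, delivering the two oxygens one after the other. Vanadium-catalysed epoxidation (VO(acac)2, t-BuOOH, CH2Cl2, 0 °C) is directed by the allylic C2 hydroxyl to the C1=C6 bond and to the hydroxyl face. It should give the vinyl epoxide [3-(benzoyloxy)-2-hydroxy-7-oxabicyclo[4.1.0]hept-4-en-1-yl]methyl benzoate F1, with the oxirane oxygen cis to the 2-hydroxyl. Pd(PPh3)4-catalysed opening with acetic acid in THF ionises the allylic C6–O bond with inversion, and acetate then attacks the allyl-palladium at C4 from the face opposite to the metal. The C4 oxygen therefore ends up cis to the C1 hydroxyl in the 4-O-acetyl derivative of the target F2. Acetate-selective methanolysis (HCl from AcCl in MeOH, 0 °C, or a lipase), under which benzoates react far more slowly, would then give 16.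

2. Step 7. Ring closure may fail in several ways:
- loss of triphenylphosphine from incompletely deprotonated salt;
- enolisation of the keto-aldehyde or attack on the benzoate by the basic ylide;
- an E-configured first olefination;
- oligomerisation instead of cyclisation.

The fallback sets out from 7 and returns at 11, building the ring by metathesis. Barbier allylation of the ketone (allyl bromide, zinc dust, THF/aq. NH4Cl), which spares the benzoate, gives 4-C-allyl-5-O-benzoyl-2,3-O-isopropylidene-D-threo-pentose diethyl dithioacetal F3 as a mixture at the new carbinol carbon. Unmasking with I2/NaHCO3 gives the corresponding hydroxy aldehyde F4, in equilibrium with its lactol. Wittig methylenation (Ph3P=CH2, THF) gives the 1,7-diene tertiary alcohol F5. Ring-closing metathesis with the second-generation Grubbs catalyst closes C4=C5 to give trans-fused [4-hydroxy-2,2-dimethyl-3a,4,5,7a-tetrahydro-1,3-benzodioxol-4-yl]methyl benzoate F6. Dehydration of the tertiary alcohol with Burgess reagent towards the doubly activated allylic C6 hydrogens then delivers the conjugated diene 11; the carbinol stereocentre is destroyed, so its configuration is irrelevant.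

3. Step 9. Acylation may occur at the C2 hydroxyl or at both hydroxyls, and the benzoate could later migrate between C3 and C2 under basic conditions. The fallback sets out from 12 and returns at 13, masking the C2 hydroxyl through its 1,3-relationship to the C7 oxygen. Methanolysis (K2CO3, MeOH) gives (1R,2R)-3-(hydroxymethyl)cyclohexa-3,5-diene-1,2-diol F7. Phenylboronic acid (CH2Cl2, MgSO4) should tie the C7 and C2 oxygens into a six-membered cyclic phenylboronate F8, because a trans-1,2-diol on the ring cannot close a five-membered boronate comfortably. Benzoylation (BzCl, pyridine) of the only free hydroxyl gives the C3 benzoate boronate F9. Aqueous work-up releases [(5R,6R)-5-(benzoyloxy)-6-hydroxy... ] diol with free C7 hydroxyl, (1R,6R)-6-hydroxy-5-(hydroxymethyl)cyclohexa-2,4-dien-1-yl benzoate F10. Primary-selective benzoylation (BzCl, 1 equiv, 2,4,6-collidine, −78 °C) then gives 13.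

Further compounds
F1 | step 10 | [3-(benzoyloxy)-2-hydroxy-7-oxabicyclo[4.1.0]hept-4-en-1-yl]methyl benzoate, oxirane oxygen cis to the 2-hydroxyl | O=C(OC[C@@]12O[C@@H]1C=C[C@@H](OC(=O)c3ccccc3)[C@@H]2O)c1ccccc1
F2 | step 10 | 4-O-acetyl derivative of target 16 | O=C(OC[C@@]1(O)C=C[C@H](OC(C)=O)[C@@H](OC(=O)c2ccccc2)[C@@H]1O)c1ccccc1
F3 | step 7 | 4-C-allyl-5-O-benzoyl-2,3-O-isopropylidene-D-threo-pentose diethyl dithioacetal (both C4 epimers) | CCSC(SCC)[C@@H](OC(C)(C)O1)[C@H]1C(O)(CC=C)COC(=O)c1ccccc1
F4 | step 7 | 4-C-allyl-5-O-benzoyl-2,3-O-isopropylidene-aldehydo-D-threo-pentose (both C4 epimers) | O=C[C@@H](OC(C)(C)O1)[C@H]1C(O)(CC=C)COC(=O)c1ccccc1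
F5 | step 7 | 2-hydroxy-2-(trans-2,2-dimethyl-5-vinyl-1,3-dioxolan-4-yl)pent-4-en-1-yl benzoate (both carbinol epimers) | C=C[C@@H](OC(C)(C)O1)[C@H]1C(O)(CC=C)COC(=O)c1ccccc1
F6 | step 7 | trans-fused [4-hydroxy-2,2-dimethyl-3a,4,5,7a-tetrahydro-1,3-benzodioxol-4-yl]methyl benzoate (both carbinol epimers) | C1=C[C@@H](OC(C)(C)O2)[C@H]2C(O)(COC(=O)c3ccccc3)C1
F7 | step 9 | (1R,2R)-3-(hydroxymethyl)cyclohexa-3,5-diene-1,2-diol | OCC1=CC=C[C@@H](O)[C@@H]1O
F8 | step 9 | cyclic phenylboronate of F7 across the C7 and C2 oxygens (C3 hydroxyl free) | B2(c3ccccc3)OCC1=CC=C[C@@H](O)[C@@H]1O2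
F9 | step 9 | C3 benzoate of boronate F8 | B2(c3ccccc3)OCC1=CC=C[C@@H](OC(=O)c3ccccc3)[C@@H]1O2
F10 | step 9 | (1R,6R)-6-hydroxy-5-(hydroxymethyl)cyclohexa-2,4-dien-1-yl benzoate | OCC1=CC=C[C@@H](OC(=O)c2ccccc2)[C@@H]1O
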